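**Plan**

1. Locants: C1(=C20H2)–C2=C3–C4–C5(CH3)–C6–C7(OAc)–C8=C9(CH3)–C10–C11 is the eleven-membered ring, C10–C11–C12–C13–C14(CH3) the cyclopentane, C8–C9–C10–C14–C15(OAc)–C16(OH) the cyclohexene. The enabling feature is quaternary C14 next to oxygen-bearing C15 and tied through C13–C12–C11 to C10: a cyclohexanone enol ether (C14=C15–O) with a propargyl arm on its β-carbon C10.
2. Cuts: C7–C8 (Nozaki–Hiyama–Kishi) and C1–C2 (Suzuki) release the C2–C7 chain; C11–C1 (acetyl equivalent on a C11 enol triflate); C13–C14 (gold, 5-endo-dig) and C10–C11 (conjugate propargylation) lead back to a 2,4-dimethyl-5-silyloxycyclohexenone built by crotylation and ring-closing metathesis.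
3. Forward order: six-membered ring, then the cyclopentene by the gold step, the C16/C15 oxygens, the C11 acetyl group, the chain by Suzuki coupling, and the eleven-membered ring last by C7–C8 closure.
4. Stereochemistry: C8/C9 come from an iridium-catalysed anti-crotylation and are later erased; they relay to C10 (propargyl anti to the C9 methyl), C14 (cis closure), C16 (hydroxylation anti to 8α-OTBS), C15 (hydroxyl-directed hydride) and C11 (hydrogenation from the α face).
5. C5 comes from (R)-3-methylglutaric acid monomethyl ester, C7 from a CBS reduction, and the E C2=C3 bond from a Takai boron olefination.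

Key step: step 9

Remark: α is the face of the six-membered ring that carries H-10 and the C14 methyl, β the face that carries C11 and C13; bicyclic intermediates are named as cis-hydrindanes with the target's locants; compounds 1, 2, 8, 12, 22, 29 and 33 are assumed to be purchased.

**Route**

Step 1
Reactants: 1 3-(tert-butyldimethylsilyloxy)propan-1-ol; 2 but-3-en-2-yl acetate (racemic)
Product: 4 (3R,4S)-1-(tert-butyldimethylsilyloxy)-4-methylhex-5-en-3-ol, via 3-(tert-butyldimethylsilyloxy)propanal 3 (not isolated)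
Conditions: [Ir(cod)Cl]2 (2.5 mol %), (S)-SEGPHOS (5 mol %), 4-cyano-3-nitrobenzoic acid (10 mol %), Cs2CO3 (20 mol %), THF, 90 °C
Reagents that add atoms: none
Why: Iridium-catalysed transfer-hydrogenative crotylation from the alcohol oxidation level (Krische crotylation) should dehydrogenate 1 to 3 and add the (E)-σ-crotyliridium species through a closed chair transition state, which gives the anti relationship, while the (S)-ligand selects the aldehyde face that leads to 3R,4S.

Step 2
Reactants: 4 (3R,4S)-1-(tert-butyldimethylsilyloxy)-4-methylhex-5-en-3-ol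
Product: 5 (3R,4S)-1,3-bis(tert-butyldimethylsilyloxy)-4-methylhex-5-ene
Conditions: TBSOTf, 2,6-lutidine, CH2Cl2, −78 → 0 °C
Reagents that add atoms: tert-butyldimethylsilyl triflate, CC(C)(C)[Si](C)(C)OS(=O)(=O)C(F)(F)F
Why: Silylation of the secondary carbinol with a silyl triflate and a hindered base is routine and masks the future C8 oxygen with a group that should last until step 16.

Step 3
Reactants: 5 (3R,4S)-1,3-bis(tert-butyldimethylsilyloxy)-4-methylhex-5-ene
Product: 6 (3R,4S)-3-(tert-butyldimethylsilyloxy)-4-methylhex-5-en-1-ol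
Conditions: HF·pyridine, pyridine, THF, 0 °C
Reagents that add atoms: none
Why: Buffered HF·pyridine should cleave the unhindered primary silyl ether much faster than the secondary one next to the methyl-bearing carbon (selective desilylation).

Step 4
Reactants: 6 (3R,4S)-3-(tert-butyldimethylsilyloxy)-4-methylhex-5-en-1-ol
Product: 7 (3R,4S)-3-(tert-butyldimethylsilyloxy)-4-methylhex-5-enal
Conditions: Dess–Martin periodinane, NaHCO3, CH2Cl2, 0 °C → rt
Reagents that add atoms: none
Why: Dess–Martin oxidation gives the β-silyloxy aldehyde under buffered neutral conditions that avoid β-elimination.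

Step 5
Reactants: 7 (3R,4S)-3-(tert-butyldimethylsilyloxy)-4-methylhex-5-enal; 8 isopropenylmagnesium bromide
Product: 9 (5R,6S)-5-(tert-butyldimethylsilyloxy)-2,6-dimethylocta-1,7-dien-3-ol (both C3 epimers)
Conditions: THF, −78 → 0 °C; aq. NH4Cl
Reagents that add atoms: none
Why: Grignard 1,2-addition brings in C14 with its methyl group; the new carbinol centre needs no control because it is oxidised in step 7.

Step 6
Reactants: 9 (5R,6S)-5-(tert-butyldimethylsilyloxy)-2,6-dimethylocta-1,7-dien-3-ol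
Product: 10 (4S,5R)-5-(tert-butyldimethylsilyloxy)-2,4-dimethylcyclohex-2-en-1-ol (both C1 epimers)
Conditions: Grubbs second-generation catalyst (5 mol %), CH2Cl2 (5 mM), 40 °C
Reagents that add atoms: none
Why: Ring-closing metathesis between the monosubstituted and the 1,1-disubstituted alkene should close the six-membered ring as the trisubstituted C14=C10 alkene, driven by loss of ethylene.

Step 7
Reactants: 10 (4S,5R)-5-(tert-butyldimethylsilyloxy)-2,4-dimethylcyclohex-2-en-1-ol
Product: 11 (4S,5R)-5-(tert-butyldimethylsilyloxy)-2,4-dimethylcyclohex-2-en-1-one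
Conditions: Dess–Martin periodinane, NaHCO3, CH2Cl2, rt
Reagents that add atoms: none
Why: Dess–Martin oxidation of the allylic alcohol gives the enone without base, which protects the β-silyloxy enone from elimination and aromatisation.

Step 8
Reactants: 11 (4S,5R)-5-(tert-butyldimethylsilyloxy)-2,4-dimethylcyclohex-2-en-1-one; 12 tributyl(propa-1,2-dien-1-yl)stannane
Product: 13 (3S,4S,5R)-1,5-bis(tert-butyldimethylsilyloxy)-2,4-dimethyl-3-(prop-2-yn-1-yl)cyclohex-1-ene
Conditions: TBSOTf (1.3 equiv), CH2Cl2, −78 °C; Et3N quench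
Reagents that add atoms: tert-butyldimethylsilyl triflate, CC(C)(C)[Si](C)(C)OS(=O)(=O)C(F)(F)F
Why: In this silyl-triflate-promoted Sakurai-type conjugate propargylation the O-silylated enone is attacked at C10 by the γ-carbon of the allenylstannane (SE2′), axially and anti to both the pseudoaxial C9 methyl and the 8-silyloxy group, which sets C10 and fixes the enol ether at C14=C15.

Step 9
Reactants: 13 (3S,4S,5R)-1,5-bis(tert-butyldimethylsilyloxy)-2,4-dimethyl-3-(prop-2-yn-1-yl)cyclohex-1-ene
Product: 14 8α-(tert-butyldimethylsilyloxy)-9α,14α-dimethyl-cis-hydrind-12-en-15-one (H-10 α)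
Conditions: Ph3PAuCl (10 mol %), AgBF4 (10 mol %), CH2Cl2/MeOH 10:1, 40 °C
Reagents that add atoms: none
Why: Cationic Ph3PAu+ binds the terminal alkyne and C14 of the silyl enol ether attacks C13 anti to gold, forming C13–C14 and an alkenylgold oxocarbenium ion; methanol then takes the silyl group and protodeauration at C12 releases the C15 ketone and the C12=C13 alkene. The closest known reaction type is the gold(I)-catalysed Conia-ene-type carbocyclisation of silyl enol ethers onto alkynes, which gives hydrindanones with quaternary centres from conjugate-propargylation products of α-substituted cyclohexenones. The cyclopentene closes in the 5-endo-dig mode. C14 is controlled by C10: the three-atom arm C11–C12–C13 can reach only the face of the enol ether on which it stands, so the fusion must be cis and the methyl group is pushed to the α face. The step needs carbon attack by the fully substituted enol carbon instead of alkyne hydration or simple desilylation, and this is secured by the enol ether regiochemistry fixed in step 8 and by the pseudoaxial propargyl group (A1,2 strain with the C14 methyl) that holds the alkyne over C14.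

Step 10
Reactants: 14 8α-(tert-butyldimethylsilyloxy)-9α,14α-dimethyl-cis-hydrind-12-en-15-one
Product: 15 8α-(tert-butyldimethylsilyloxy)-16β-hydroxy-9α,14α-dimethyl-cis-hydrind-12-en-15-one
Conditions: KHMDS, THF, −78 °C; 2-(phenylsulfonyl)-3-phenyloxaziridine, −78 °C; aq. NH4Cl
Reagents that add atoms: 2-(phenylsulfonyl)-3-phenyloxaziridine, O=S(=O)(c1ccccc1)N1OC1c1ccccc1
Why: In this Davis oxidation the potassium enolate can form only toward C16 because C14 is quaternary, and the oxaziridine should deliver oxygen axially to the β face, anti to the adjacent axial 8α-silyloxy group, which sets C16.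

Step 11
Reactants: 15 8α-(tert-butyldimethylsilyloxy)-16β-hydroxy-9α,14α-dimethyl-cis-hydrind-12-en-15-one
Product: 16 8α-(tert-butyldimethylsilyloxy)-9α,14α-dimethyl-cis-hydrind-12-ene-15α,16β-diol
Conditions: Me4NBH(OAc)3, MeCN/AcOH 1:1, −30 °C
Reagents that add atoms: none
Why: In this hydroxyl-directed Evans–Saksena reduction the C16 hydroxyl exchanges onto boron and hydride is delivered intramolecularly to the β face of C15 (the α face is also shielded by the axial 8α-silyloxy group), which gives the 15α-alcohol of the trans-diol.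

Step 12
Reactants: 16 8α-(tert-butyldimethylsilyloxy)-9α,14α-dimethyl-cis-hydrind-12-ene-15α,16β-diol
Product: 18 15α-acetoxy-8α-(tert-butyldimethylsilyloxy)-16β-(triisopropylsilyloxy)-9α,14α-dimethyl-cis-hydrind-12-ene, via 16β-triisopropylsilyl ether 15α-alcohol 17 (not isolated)
Conditions: TIPSOTf (1.1 equiv), 2,6-lutidine, CH2Cl2, −78 → 0 °C; then Ac2O, Et3N, DMAP, rt → 40 °C
Reagents that add atoms: triisopropylsilyl triflate, CC(C)[Si](C(C)C)(C(C)C)OS(=O)(=O)C(F)(F)F; acetic anhydride, CC(=O)OC(C)=O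
Why: The bulky silyl triflate should take the less hindered C16 hydroxyl (the C15 hydroxyl is neopentyl), after which DMAP-catalysed acetylation installs the final C15 acetate in the same flask without touching a stereocentre.

Step 13
Reactants: 18 15α-acetoxy-8α-(tert-butyldimethylsilyloxy)-16β-(triisopropylsilyloxy)-9α,14α-dimethyl-cis-hydrind-12-ene
Product: 19 15α-acetoxy-8α-(tert-butyldimethylsilyloxy)-16β-(triisopropylsilyloxy)-9α,14α-dimethyl-cis-hydrind-12-en-11-one
Conditions: Rh2(cap)4 (1 mol %), t-BuOOH (70 % aq., 5 equiv), K2CO3, CH2Cl2, rt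
Reagents that add atoms: tert-butyl hydroperoxide, CC(C)(C)OO
Why: Dirhodium-caprolactamate-catalysed allylic oxidation with TBHP should convert the only allylic methylene, C11, into the enone carbonyl, because the other allylic position C14 is quaternary and the neopentyl terminus C13 is the more hindered end of the allyl radical.

Step 14
Reactants: 19 15α-acetoxy-8α-(tert-butyldimethylsilyloxy)-16β-(triisopropylsilyloxy)-9α,14α-dimethyl-cis-hydrind-12-en-11-one
Product: 20 15α-acetoxy-8α-(tert-butyldimethylsilyloxy)-16β-(triisopropylsilyloxy)-9α,14α-dimethyl-cis-hydrindan-11-one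
Conditions: H2 (1 atm), 10 % Pd/C, EtOAc, rt
Reagents that add atoms: none
Why: Heterogeneous hydrogenation saturates the enone C12=C13 bond without creating a stereocentre, and the cis ring fusion at C10 is the stable arrangement next to the ketone.

Step 15
Reactants: 20 15α-acetoxy-8α-(tert-butyldimethylsilyloxy)-16β-(triisopropylsilyloxy)-9α,14α-dimethyl-cis-hydrindan-11-one
Product: 21 15α-acetoxy-8α-(tert-butyldimethylsilyloxy)-16β-(triisopropylsilyloxy)-9α,14α-dimethyl-cis-hydrind-11-en-11-yl triflate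
Conditions: KHMDS, THF, −78 °C; PhNTf2, −78 → 0 °C
Reagents that add atoms: N-phenylbis(trifluoromethanesulfonimide), O=S(=O)(N(c1ccccc1)S(=O)(=O)C(F)(F)F)C(F)(F)F
Why: Kinetic deprotonation should occur at the C12 methylene and not at the hindered ring-fusion methine C10, and O-triflation of that enolate gives the C11=C12 enol triflate.

Step 16
Reactants: 21 15α-acetoxy-8α-(tert-butyldimethylsilyloxy)-16β-(triisopropylsilyloxy)-9α,14α-dimethyl-cis-hydrind-11-en-11-yl triflate; 22 tributyl(1-ethoxyvinyl)stannane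
Product: 25 11-acetyl-15α-acetoxy-16β-(triisopropylsilyloxy)-9α,14α-dimethyl-cis-hydrind-11-en-8α-ol, via 1-ethoxyvinyl diene 23 (not isolated), via 8α-silyloxy acetyl enone 24 (not isolated)
Conditions: Pd(PPh3)4 (5 mol %), LiCl, THF, 65 °C; then 48 % aq. HF, MeCN, 0 °C → rt
Reagents that add atoms: water, O
Why: Stille coupling with the 1-ethoxyvinyl stannane (an acetyl anion equivalent) joins C1 and C20 to C11, and the aqueous HF treatment hydrolyses the enol ether to the methyl ketone and should remove the secondary TBS ether faster than the TIPS ether.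

Step 17
Reactants: 25 11-acetyl-15α-acetoxy-16β-(triisopropylsilyloxy)-9α,14α-dimethyl-cis-hydrind-11-en-8α-ol
Product: 26 11β-acetyl-15α-acetoxy-16β-(triisopropylsilyloxy)-9α,14α-dimethyl-cis-hydrindan-8α-ol (H-11 α)
Conditions: H2 (1 atm), [Ir(cod)(PCy3)(py)]PF6 (Crabtree's catalyst, 10 mol %), CH2Cl2, rt
Reagents that add atoms: none
Why: Homogeneous hydrogenation should deliver hydrogen to the convex α face of the cyclopentene (the side of H-10, now free of the bulky silyl ether and able to bind iridium through the 8α-hydroxyl), so that C11 receives its hydrogen α and the acetyl group ends β, cis to the C10–C9 bond.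

Step 18
Reactants: 26 11β-acetyl-15α-acetoxy-16β-(triisopropylsilyloxy)-9α,14α-dimethyl-cis-hydrindan-8α-ol
Product: 27 11β-acetyl-15α-acetoxy-16β-(triisopropylsilyloxy)-9α,14α-dimethyl-cis-hydrindan-8-one
Conditions: Dess–Martin periodinane, NaHCO3, CH2Cl2, rt
Reagents that add atoms: none
Why: Buffered Dess–Martin oxidation turns the C8 carbinol into the ketone without enolising the C11 centre.

Step 19
Reactants: 27 11β-acetyl-15α-acetoxy-16β-(triisopropylsilyloxy)-9α,14α-dimethyl-cis-hydrindan-8-one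
Product: 28 bis(enol triflate): 15α-acetoxy-16β-(triisopropylsilyloxy)-9,14α-dimethyl-11β-(1-triflyloxyvinyl)-cis-hydrind-8-en-8-yl triflate
Conditions: KHMDS (2.3 equiv), THF, −78 °C; PhNTf2 (2.5 equiv), −78 → 0 °C
Reagents that add atoms: N-phenylbis(trifluoromethanesulfonimide), O=S(=O)(N(c1ccccc1)S(=O)(=O)C(F)(F)F)C(F)(F)F
Why: Double kinetic enolisation should take the methyl group of the acetyl unit and, at the ring ketone, the axial hydrogen on C9 rather than the equatorial, oxygen-deactivated hydrogen on silyloxy-bearing C16, and both enolates are trapped as triflates (C1=C20 and C8=C9).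

Step 20
Reactants: 29 (R)-5-methoxy-3-methyl-5-oxopentanoic acid
Product: 30 methyl (R)-5-hydroxy-3-methylpentanoate
Conditions: BH3·SMe2, THF, 0 °C → rt; MeOH
Reagents that add atoms: none
Why: Borane reduces the free carboxylic acid chemoselectively in the presence of the methyl ester and leaves the C5 centre untouched.

Step 21
Reactants: 30 methyl (R)-5-hydroxy-3-methylpentanoate
Product: 31 methyl (R)-3-methyl-5-(triethylsilyloxy)pentanoate
Conditions: Et3SiCl, imidazole, CH2Cl2, 0 °C
Reagents that add atoms: chlorotriethylsilane, CC[Si](Cl)(CC)CC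
Why: Immediate silylation prevents lactonisation and installs a primary triethylsilyl ether that can later be oxidised directly.

Step 22
Reactants: 31 methyl (R)-3-methyl-5-(triethylsilyloxy)pentanoate
Product: 32 (R)-3-methyl-5-(triethylsilyloxy)pentanal
Conditions: DIBAL-H, CH2Cl2, −78 °C; Rochelle salt
Reagents that add atoms: none
Why: Partial reduction with DIBAL-H at low temperature stops at the aldehyde through the stable tetrahedral aluminate.

Step 23
Reactants: 32 (R)-3-methyl-5-(triethylsilyloxy)pentanal; 33 2-(dichloromethyl)-4,4,5,5-tetramethyl-1,3,2-dioxaborolane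
Product: 34 (S,E)-triethyl{[3-methyl-6-(4,4,5,5-tetramethyl-1,3,2-dioxaborolan-2-yl)hex-5-en-1-yl]oxy}silane
Conditions: CrCl2, LiI, THF, rt
Reagents that add atoms: none
Why: Takai-type olefination with the gem-dichromium reagent generated from the dichloromethylboronate should give the (E)-alkenylboronate, which supplies C2 and fixes the C2=C3 geometry.

Step 24
Reactants: 28 bis(enol triflate); 34 (S,E)-alkenylboronate
Product: 35 15α-acetoxy-16β-(triisopropylsilyloxy)-9,14α-dimethyl-11β-[(3E,6S)-6-methyl-8-(triethylsilyloxy)octa-1,3-dien-2-yl]-cis-hydrind-8-en-8-yl triflate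
Conditions: Pd(PPh3)4 (5 mol %), aq. K3PO4, dioxane, rt
Reagents that add atoms: none
Why: Suzuki–Miyaura coupling should occur only at the unhindered 1,1-disubstituted C1 triflate, because oxidative addition to the tetrasubstituted C8 triflate flanked by the C9 methyl and the silyloxy-bearing C16 is much slower, and the alkene geometry is retained.

Step 25
Reactants: 35 diene triflate with C7 triethylsilyl ether
Product: 36 15α-acetoxy-16β-(triisopropylsilyloxy)-9,14α-dimethyl-11β-[(3E,6S)-6-methyl-8-oxoocta-1,3-dien-2-yl]-cis-hydrind-8-en-8-yl triflate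
Conditions: (COCl)2, DMSO, CH2Cl2, −78 → −40 °C; Et3N
Reagents that add atoms: none
Why: Swern conditions oxidise primary triethylsilyl ethers directly to aldehydes, while the secondary TIPS ether, the acetate, the diene and the triflate should be untouched.

Step 26
Reactants: 36 aldehyde triflate
Product: 37 7-O-deacetyl-16-O-triisopropylsilyl target (macrocyclic C7 alcohol, both C7 epimers)
Conditions: CrCl2 (10 equiv), NiCl2 (cat.), DMF, rt → 50 °C, 2 mM, slow addition
Reagents that add atoms: none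
Why: In this Nozaki–Hiyama–Kishi macrocyclisation nickel inserts into the alkenyl triflate, transmetalation gives the alkenylchromium(III) species and its chemoselective addition to the aldehyde closes the eleven-membered ring by C7–C8; both C7 epimers are carried on.

Step 27
Reactants: 37 macrocyclic C7 alcohol
Product: 38 7-oxo-7-deacetoxy-16-O-triisopropylsilyl target (macrocyclic enone)
Conditions: Dess–Martin periodinane, NaHCO3, CH2Cl2, rt
Reagents that add atoms: none
Why: Dess–Martin oxidation converges both carbinol epimers on one enone in which C7 can be set by a reagent.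

Step 28
Reactants: 38 macrocyclic enone
Product: 39 (7S)-7-O-deacetyl-16-O-triisopropylsilyl target
Conditions: (R)-2-methyl-CBS-oxazaborolidine (0.5 equiv), catecholborane, toluene, −78 °C
Reagents that add atoms: none
Why: In this Corey–Bakshi–Shibata reduction the tetrasubstituted alkenyl group acts as the large substituent, so the (R)-catalyst should deliver hydride to the face that gives 7S, and catecholborane at low temperature avoids hydroboration of the diene.

Step 29
Reactants: 39 (7S)-alcohol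
Product: 40 16-O-triisopropylsilyl target
Conditions: Ac2O, Et3N, DMAP, CH2Cl2, rt
Reagents that add atoms: acetic anhydride, CC(=O)OC(C)=O
Why: DMAP-catalysed acetylation of the only free hydroxyl installs the C7 acetate with retention.

Step 30
Reactants: 40 16-O-triisopropylsilyl target
Product: 41 CNP0323842.1 (target)
Conditions: HF·pyridine, pyridine, THF, rt
Reagents that add atoms: none
Why: Fluoride-mediated desilylation under weakly acidic conditions frees the C16 hydroxyl and should not allow acetyl migration from C15.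

**Compound list**

1 | 3-(tert-butyldimethylsilyloxy)propan-1-ol | OCCCO[Si](C)(C)C(C)(C)C | starting material
2 | but-3-en-2-yl acetate (racemic) | CC(OC(C)=O)C=C | starting material
3 | 3-(tert-butyldimethylsilyloxy)propanal | O=CCCO[Si](C)(C)C(C)(C)C | intermediate (not isolated)
4 | (3R,4S)-1-(tert-butyldimethylsilyloxy)-4-methylhex-5-en-3-ol | CC(C)(C)[Si](C)(C)OCC[C@@H](O)[C@@H](C)C=C | intermediate
5 | (3R,4S)-1,3-bis(tert-butyldimethylsilyloxy)-4-methylhex-5-ene | CC(C)(C)[Si](C)(C)OCC[C@@H](O[Si](C)(C)C(C)(C)C)[C@@H](C)C=C | intermediate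
6 | (3R,4S)-3-(tert-butyldimethylsilyloxy)-4-methylhex-5-en-1-ol | OCC[C@@H](O[Si](C)(C)C(C)(C)C)[C@@H](C)C=C | intermediate
7 | (3R,4S)-3-(tert-butyldimethylsilyloxy)-4-methylhex-5-enal | O=CC[C@@H](O[Si](C)(C)C(C)(C)C)[C@@H](C)C=C | intermediate
8 | isopropenylmagnesium bromide | C=C(C)[Mg]Br | starting material
9 | (5R,6S)-5-(tert-butyldimethylsilyloxy)-2,6-dimethylocta-1,7-dien-3-ol (both C3 epimers) | C=C(C)C(O)C[C@@H](O[Si](C)(C)C(C)(C)C)[C@@H](C)C=C | intermediate
10 | (4S,5R)-5-(tert-butyldimethylsilyloxy)-2,4-dimethylcyclohex-2-en-1-ol (both C1 epimers) | OC1C[C@@H](O[Si](C)(C)C(C)(C)C)[C@@H](C)C=C1C | intermediate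
11 | (4S,5R)-5-(tert-butyldimethylsilyloxy)-2,4-dimethylcyclohex-2-en-1-one | O=C1C[C@@H](O[Si](C)(C)C(C)(C)C)[C@@H](C)C=C1C | intermediate
12 | tributyl(propa-1,2-dien-1-yl)stannane | C=C=C[Sn](CCCC)(CCCC)CCCC | starting material
13 | (3S,4S,5R)-1,5-bis(tert-butyldimethylsilyloxy)-2,4-dimethyl-3-(prop-2-yn-1-yl)cyclohex-1-ene (key-step precursor) | CC1=C(O[Si](C)(C)C(C)(C)C)C[C@@H](O[Si](C)(C)C(C)(C)C)[C@@H](C)[C@@H]1CC#C | intermediate
14 | 8α-(tert-butyldimethylsilyloxy)-9α,14α-dimethyl-cis-hydrind-12-en-15-one (key-step product) | CC(C)(C)[Si](C)(C)O[C@H]1[C@@H](C)[C@@H]2CC=C[C@]2(C)C(=O)C1 | intermediate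
15 | 8α-(tert-butyldimethylsilyloxy)-16β-hydroxy-9α,14α-dimethyl-cis-hydrind-12-en-15-one | CC(C)(C)[Si](C)(C)O[C@H]1[C@@H](C)[C@@H]2CC=C[C@]2(C)C(=O)[C@@H]1O | intermediate
16 | 8α-(tert-butyldimethylsilyloxy)-9α,14α-dimethyl-cis-hydrind-12-ene-15α,16β-diol | CC(C)(C)[Si](C)(C)O[C@H]1[C@@H](C)[C@@H]2CC=C[C@]2(C)[C@@H](O)[C@@H]1O | intermediate
17 | 8α-(tert-butyldimethylsilyloxy)-16β-(triisopropylsilyloxy)-9α,14α-dimethyl-cis-hydrind-12-en-15α-ol | CC(C)(C)[Si](C)(C)O[C@H]1[C@@H](C)[C@@H]2CC=C[C@]2(C)[C@@H](O)[C@@H]1O[Si](C(C)C)(C(C)C)C(C)C | intermediate (not isolated)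
18 | 15α-acetoxy-8α-(tert-butyldimethylsilyloxy)-16β-(triisopropylsilyloxy)-9α,14α-dimethyl-cis-hydrind-12-ene | CC(C)(C)[Si](C)(C)O[C@H]1[C@@H](C)[C@@H]2CC=C[C@]2(C)[C@@H](OC(C)=O)[C@@H]1O[Si](C(C)C)(C(C)C)C(C)C | intermediate
19 | 15α-acetoxy-8α-(tert-butyldimethylsilyloxy)-16β-(triisopropylsilyloxy)-9α,14α-dimethyl-cis-hydrind-12-en-11-one | CC(C)(C)[Si](C)(C)O[C@H]1[C@@H](C)[C@@H]2C(=O)C=C[C@]2(C)[C@@H](OC(C)=O)[C@@H]1O[Si](C(C)C)(C(C)C)C(C)C | intermediate
20 | 15α-acetoxy-8α-(tert-butyldimethylsilyloxy)-16β-(triisopropylsilyloxy)-9α,14α-dimethyl-cis-hydrindan-11-one | CC(C)(C)[Si](C)(C)O[C@H]1[C@@H](C)[C@@H]2C(=O)CC[C@]2(C)[C@@H](OC(C)=O)[C@@H]1O[Si](C(C)C)(C(C)C)C(C)C | intermediate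
21 | 15α-acetoxy-8α-(tert-butyldimethylsilyloxy)-16β-(triisopropylsilyloxy)-9α,14α-dimethyl-cis-hydrind-11-en-11-yl triflate | CC(C)(C)[Si](C)(C)O[C@H]1[C@@H](C)[C@@H]2C(OS(=O)(=O)C(F)(F)F)=CC[C@]2(C)[C@@H](OC(C)=O)[C@@H]1O[Si](C(C)C)(C(C)C)C(C)C | intermediate
22 | tributyl(1-ethoxyvinyl)stannane | CCCC[Sn](CCCC)(CCCC)C(=C)OCC | starting material
23 | 11-(1-ethoxyvinyl)-15α-acetoxy-8α-(tert-butyldimethylsilyloxy)-16β-(triisopropylsilyloxy)-9α,14α-dimethyl-cis-hydrind-11-ene | CC(C)(C)[Si](C)(C)O[C@H]1[C@@H](C)[C@@H]2C(C(=C)OCC)=CC[C@]2(C)[C@@H](OC(C)=O)[C@@H]1O[Si](C(C)C)(C(C)C)C(C)C | intermediate (not isolated)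
24 | 11-acetyl-15α-acetoxy-8α-(tert-butyldimethylsilyloxy)-16β-(triisopropylsilyloxy)-9α,14α-dimethyl-cis-hydrind-11-ene | CC(C)(C)[Si](C)(C)O[C@H]1[C@@H](C)[C@@H]2C(C(C)=O)=CC[C@]2(C)[C@@H](OC(C)=O)[C@@H]1O[Si](C(C)C)(C(C)C)C(C)C | intermediate (not isolated)
25 | 11-acetyl-15α-acetoxy-16β-(triisopropylsilyloxy)-9α,14α-dimethyl-cis-hydrind-11-en-8α-ol | O[C@H]1[C@@H](C)[C@@H]2C(C(C)=O)=CC[C@]2(C)[C@@H](OC(C)=O)[C@@H]1O[Si](C(C)C)(C(C)C)C(C)C | intermediate
26 | 11β-acetyl-15α-acetoxy-16β-(triisopropylsilyloxy)-9α,14α-dimethyl-cis-hydrindan-8α-ol (H-11 α) | O[C@H]1[C@@H](C)[C@@H]2[C@H](C(C)=O)CC[C@]2(C)[C@@H](OC(C)=O)[C@@H]1O[Si](C(C)C)(C(C)C)C(C)C | intermediate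
27 | 11β-acetyl-15α-acetoxy-16β-(triisopropylsilyloxy)-9α,14α-dimethyl-cis-hydrindan-8-one | O=C1[C@@H](C)[C@@H]2[C@H](C(C)=O)CC[C@]2(C)[C@@H](OC(C)=O)[C@@H]1O[Si](C(C)C)(C(C)C)C(C)C | intermediate
28 | 15α-acetoxy-16β-(triisopropylsilyloxy)-9,14α-dimethyl-11β-(1-triflyloxyvinyl)-cis-hydrind-8-en-8-yl triflate | FC(F)(F)S(=O)(=O)OC1=C(C)[C@@H]2[C@H](C(=C)OS(=O)(=O)C(F)(F)F)CC[C@]2(C)[C@@H](OC(C)=O)[C@@H]1O[Si](C(C)C)(C(C)C)C(C)C | intermediate
29 | (R)-5-methoxy-3-methyl-5-oxopentanoic acid | OC(=O)C[C@@H](C)CC(=O)OC | starting material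
30 | methyl (R)-5-hydroxy-3-methylpentanoate | OCC[C@@H](C)CC(=O)OC | intermediate
31 | methyl (R)-3-methyl-5-(triethylsilyloxy)pentanoate | CC[Si](CC)(CC)OCC[C@@H](C)CC(=O)OC | intermediate
32 | (R)-3-methyl-5-(triethylsilyloxy)pentanal | CC[Si](CC)(CC)OCC[C@@H](C)CC=O | intermediate
33 | 2-(dichloromethyl)-4,4,5,5-tetramethyl-1,3,2-dioxaborolane | ClC(Cl)B1OC(C)(C)C(C)(C)O1 | starting material
34 | (S,E)-triethyl{[3-methyl-6-(4,4,5,5-tetramethyl-1,3,2-dioxaborolan-2-yl)hex-5-en-1-yl]oxy}silane | CC[Si](CC)(CC)OCC[C@@H](C)C/C=C/B1OC(C)(C)C(C)(C)O1 | intermediate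
35 | 15α-acetoxy-16β-(triisopropylsilyloxy)-9,14α-dimethyl-11β-[(3E,6S)-6-methyl-8-(triethylsilyloxy)octa-1,3-dien-2-yl]-cis-hydrind-8-en-8-yl triflate | FC(F)(F)S(=O)(=O)OC1=C(C)[C@@H]2[C@H](C(=C)/C=C/C[C@H](C)CCO[Si](CC)(CC)CC)CC[C@]2(C)[C@@H](OC(C)=O)[C@@H]1O[Si](C(C)C)(C(C)C)C(C)C | intermediate
36 | 15α-acetoxy-16β-(triisopropylsilyloxy)-9,14α-dimethyl-11β-[(3E,6S)-6-methyl-8-oxoocta-1,3-dien-2-yl]-cis-hydrind-8-en-8-yl triflate | FC(F)(F)S(=O)(=O)OC1=C(C)[C@@H]2[C@H](C(=C)/C=C/C[C@H](C)CC=O)CC[C@]2(C)[C@@H](OC(C)=O)[C@@H]1O[Si](C(C)C)(C(C)C)C(C)C | intermediate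
37 | 7-O-deacetyl-16-O-triisopropylsilyl target (both C7 epimers) | C=C1/C=C/C[C@H](C)CC(O)C2=C(C)[C@@H]3[C@H]1CC[C@]3(C)[C@@H](OC(C)=O)[C@@H]2O[Si](C(C)C)(C(C)C)C(C)C | intermediate
38 | 7-oxo-7-deacetoxy-16-O-triisopropylsilyl target | C=C1/C=C/C[C@H](C)CC(=O)C2=C(C)[C@@H]3[C@H]1CC[C@]3(C)[C@@H](OC(C)=O)[C@@H]2O[Si](C(C)C)(C(C)C)C(C)C | intermediate
39 | (7S)-7-O-deacetyl-16-O-triisopropylsilyl target | C=C1/C=C/C[C@H](C)C[C@H](O)C2=C(C)[C@@H]3[C@H]1CC[C@]3(C)[C@@H](OC(C)=O)[C@@H]2O[Si](C(C)C)(C(C)C)C(C)C | intermediate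
40 | 16-O-triisopropylsilyl target | C=C1/C=C/C[C@H](C)C[C@H](OC(C)=O)C2=C(C)[C@@H]3[C@H]1CC[C@]3(C)[C@@H](OC(C)=O)[C@@H]2O[Si](C(C)C)(C(C)C)C(C)C | intermediate
41 | CNP0323842.1 | C=C1/C=C/C[C@H](C)C[C@H](OC(C)=O)C2=C(C)[C@@H]3[C@H]1CC[C@]3(C)[C@@H](OC(C)=O)[C@@H]2O | target

**Step count**

Total: 30 steps. Longest linear sequence: 26 steps (steps 1–19 and 24–30); the side chain takes 4 steps (20–23).

**Steps most likely to fail**

Step 26. Nickel insertion into the hindered tetrasubstituted triflate is slow and the closure must overcome the transannular strain of an eleven-membered ring with two E alkenes, so reduction of the triflate and intermolecular coupling may outrun cyclisation. The fallback moves the ring closure to C2=C3 and joins C7 to C8 intermolecularly, where excess aldehyde and normal concentration can be used. Bis-triflate 28 would be coupled site-selectively with vinylboronic acid pinacol ester (Pd(PPh3)4, aq. K3PO4) to give the 11β-(buta-1,3-dien-2-yl) C8 triflate F1. Aldehyde 32 would be methylenated (Ph3P=CH2) to (S)-triethyl[(3-methylhex-5-en-1-yl)oxy]silane F2 and oxidised under Swern conditions to (S)-3-methylhex-5-enal F3. Intermolecular Nozaki–Hiyama–Kishi coupling of F1 with excess F3 would give the open-chain C7 carbinol F4. Ring-closing metathesis (Grubbs second-generation catalyst, high dilution) between the two terminal vinyl groups would then form C2=C3 and return to macrocyclic alcohol 37.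

Step 24. The palladium catalyst may also insert into the C8 triflate, giving double coupling or coupling at the wrong site. The fallback makes the two triflates one after the other. Hydroxy ketone 26 would be treated with KHMDS (2.1 equiv) and PhNTf2 (1.05 equiv) at −78 °C, where the methyl-ketone enolate is triflated and the hindered secondary alkoxide is left, to give the C1 enol triflate 8α-alcohol F5. Suzuki coupling of F5 with 34 would give the diene 8α-alcohol F6, and Dess–Martin oxidation the diene C8 ketone F7. Kinetic enolisation toward C9 and triflation (KHMDS, PhNTf2) would then return to diene triflate 35.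

Step 13. Hydrogen abstraction gives an allyl radical that may be oxygenated at C13 with a shift of the double bond, or the hindered methylene may react too slowly and the enone over-oxidise. The fallback uses an ene/[2,3]-sigmatropic sequence that places oxygen on the carbon that loses hydrogen. Alkene 18 would be treated with SeO2 (cat.) and t-BuOOH in CH2Cl2 to give the C11 allylic alcohol F8, and oxidation of F8 with Dess–Martin periodinane or MnO2 would return to enone 19.

**Further compounds**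

F1 | step 26 | 15α-acetoxy-11β-(buta-1,3-dien-2-yl)-16β-(triisopropylsilyloxy)-9,14α-dimethyl-cis-hydrind-8-en-8-yl triflate | FC(F)(F)S(=O)(=O)OC1=C(C)[C@@H]2[C@H](C(=C)C=C)CC[C@]2(C)[C@@H](OC(C)=O)[C@@H]1O[Si](C(C)C)(C(C)C)C(C)C
F2 | step 26 | (S)-triethyl[(3-methylhex-5-en-1-yl)oxy]silane | C=CC[C@H](C)CCO[Si](CC)(CC)CC
F3 | step 26 | (S)-3-methylhex-5-enal | C=CC[C@H](C)CC=O
F4 | step 26 | open-chain C7 carbinol: 15α-acetoxy-11β-(buta-1,3-dien-2-yl)-8-[(3S)-1-hydroxy-3-methylhex-5-en-1-yl]-16β-(triisopropylsilyloxy)-9,14α-dimethyl-cis-hydrind-8-ene (both C7 epimers) | C=CC[C@H](C)CC(O)C1=C(C)[C@@H]2[C@H](C(=C)C=C)CC[C@]2(C)[C@@H](OC(C)=O)[C@@H]1O[Si](C(C)C)(C(C)C)C(C)C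
F5 | step 24 | 15α-acetoxy-16β-(triisopropylsilyloxy)-9α,14α-dimethyl-11β-(1-triflyloxyvinyl)-cis-hydrindan-8α-ol | O[C@H]1[C@@H](C)[C@@H]2[C@H](C(=C)OS(=O)(=O)C(F)(F)F)CC[C@]2(C)[C@@H](OC(C)=O)[C@@H]1O[Si](C(C)C)(C(C)C)C(C)C
F6 | step 24 | 15α-acetoxy-16β-(triisopropylsilyloxy)-9α,14α-dimethyl-11β-[(3E,6S)-6-methyl-8-(triethylsilyloxy)octa-1,3-dien-2-yl]-cis-hydrindan-8α-ol | O[C@H]1[C@@H](C)[C@@H]2[C@H](C(=C)/C=C/C[C@H](C)CCO[Si](CC)(CC)CC)CC[C@]2(C)[C@@H](OC(C)=O)[C@@H]1O[Si](C(C)C)(C(C)C)C(C)C
F7 | step 24 | 15α-acetoxy-16β-(triisopropylsilyloxy)-9α,14α-dimethyl-11β-[(3E,6S)-6-methyl-8-(triethylsilyloxy)octa-1,3-dien-2-yl]-cis-hydrindan-8-one | O=C1[C@@H](C)[C@@H]2[C@H](C(=C)/C=C/C[C@H](C)CCO[Si](CC)(CC)CC)CC[C@]2(C)[C@@H](OC(C)=O)[C@@H]1O[Si](C(C)C)(C(C)C)C(C)C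
F8 | step 13 | 15α-acetoxy-8α-(tert-butyldimethylsilyloxy)-16β-(triisopropylsilyloxy)-9α,14α-dimethyl-cis-hydrind-12-en-11-ol (C11 epimers) | CC(C)(C)[Si](C)(C)O[C@H]1[C@@H](C)[C@@H]2C(O)C=C[C@]2(C)[C@@H](OC(C)=O)[C@@H]1O[Si](C(C)C)(C(C)C)C(C)C
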